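## Structural features

Compound 25 is a trans-(2R,3R)-flavanonol. Aromatic ring A and dihydropyranone ring C are fused through C4a–C8a, and the 2',4'-dihydroxyphenyl ring B sits on C2. Ring A carries no hydrogen: oxygen at C5, C7 and C8a alternates with carbon, namely the C4 carbonyl on C4a, a 3-hydroxy-3-methylbutyl chain on C6, and a lavandulyl chain bound through its CH2 group on C8.

C2 and C3 are adjacent and must be trans. The third stereocentre, the branching carbon of the lavandulyl chain, lies two bonds outside ring A and cannot steer C2 or C3. It is S in 25 but has the same spatial arrangement as in the R-configured alcohol 10, because CH2–aryl ranks below isopropenyl whereas CH2–OH ranks above it.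

Three features are fragile:
- The two lavandulyl alkenes and the tertiary alcohol can be trapped as chromans by the neighbouring C5 and C7 phenols in acid.
- The C2–O1 bond is benzylic to an ortho/para-dioxygenated ring, so it ionises easily and C2 can epimerise.
- The α-ketol is dehydrogenated to the flavonol by base and air.

Ring A is unsymmetrical, so the oxygens at C5 and C8a, both ortho to the carbonyl, must be told apart; otherwise ring C closes the wrong way and the C6 and C8 chains swap places.

The real difficulty has three parts: filling all six positions of ring A in order, acylating the last position C4a between two oxygens, and oxygenating C2=C3 beside more electron-rich alkenes.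

The key step uses the fact that C4 is a single carbonyl carbon between C4a of ring A and the C3=C2 styrenyl unit of ring B. C4 and its oxygen can therefore be inserted as a one-carbon gas between two finished halves.

## Logic of the disconnections

**25 to 23.** Only heteroatom bonds are cut: four aryl O–CH2 acetal bonds and the tertiary O–Si bond. All carbon–carbon bonds and all three stereocentres are thus in place before the sensitive phenols appear. The forward step must free five hydroxyls without strong Brønsted acid, since free C5 and C7 phenols next to alkenes and a tertiary alcohol would close to chromans.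

**23 to 21 (through 22).** The O1–C2 bond is cut, which opens ring C to an epoxy ketone. C3 keeps the epoxide oxygen, and C2 is set by backside attack of the C8a oxygen. One stereodefined oxirane therefore stands for both stereocentres. The forward step needs the C8a oxygen free while the C5 oxygen stays blocked. It also needs opening at C2 (6-endo) rather than at C3 (5-exo), which calls for neutral-to-acidic rather than phenoxide conditions.

**21 to 20.** The two C–O bonds of the oxirane are cut, leaving a planar E-enone with no stereocentre in the three-carbon bridge. The oxidant must be nucleophilic so that it attacks only the electron-poor C2=C3 bond and ignores the lavandulyl alkenes. A chiral catalyst must choose the face, because the resident stereocentre is too remote.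

**20 to 13 + 19 + 18.** C4a–C4 and C3–C4 are cut together, so the molecule falls into a ring A halide, a one-carbon unit and a ring B alkenylboronate of similar size. This is the point of highest convergence. It avoids adding a hindered ring A organometallic to a cinnamoyl electrophile that also accepts 1,4-addition. The forward step needs uptake of 19 to outrun direct coupling at a doubly ortho-substituted carbon, and it must keep the E geometry.

**18 to 15 + 16, and 15 to 14.** The C2=C3 double bond is cut, so C3 comes from the methylene carbon of 16 and C2 from the formyl carbon of 15. One olefination replaces a homologation-to-alkyne and hydroboration sequence. It must deliver the E isomer. 15 differs from 14 only by two acetal O–C bonds.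

**13 to 9 + 12, and 12 to 11 to 10.** The C8–CH2 bond is cut with the arene as electrophile and the side chain as an alkylzinc nucleophile.
- The reverse polarity was set aside. An aryllithium at C8 or C4a would sit ortho to the silyl ether and could undergo 1,3 oxygen-to-carbon silyl migration at the temperatures a β-branched halide requires. The allylic β-hydrogen of 11 also invites elimination.
- Because 9 is symmetric, either iodine gives the same product, and the iodine left over is exactly the C4a handle of the key step.
- The demand is mono-coupling, with reductive elimination faster than β-hydride elimination.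
- The stereocentre of 10 is never touched.

**9 to 8.** Both C–I bonds are cut. The two open ring positions are equivalent and strongly activated, so no regiochemical question exists. The forward iodination is placed before any alkene enters the molecule, which removes the chemoselectivity problem of an electrophilic iodine source.

**8 to 6 + 3 (through 7), 6 to 5 to 4, and 3 to 2 to 1.** The C6–CH2 bond is cut.
- In 6 the only position flanked by two acetal directing groups is C6, and the bulky silyl ether shields the other two. One directed lithiation is therefore site-selective, and the anion is para to the silyl ether, where no silyl migration is possible.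
- The electrophile 3 is an unbranched primary iodide.
- 6 goes back to 4 by two O-protections. These create the C5/C7 versus C8a distinction at the very start.
- 3 goes back to 1 by selective substitution of the primary hydroxyl and silylation of the tertiary one.

## Other disconnections considered

**Alternative 1:** The cut is C4a–C5. It unravels ring A into a C8–C7–C6–C5 β-keto ester chain attached to C8a of the enantiopure dihydropyranone A2.

*Forward key step.* Base would deprotonate A2, C4a of the extended enolate would attack the C5 ester, and loss of the ester alkoxy group with tautomerisation would give the flavanonol A1 with free C5 and C7 hydroxyls.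

*In favour (structure).*
- The order of the ring A substituents is written into an open chain, so no substitution on a crowded arene is needed.
- O1–C8a exists before ring A, so the C5/C8a ambiguity never arises. On this point it is better than the chosen plan, which spends an orthogonal silyl ether on the problem.
- C2 and C3 could be set on a small ring before any lavandulyl alkene is present, which widens the choice of oxidants. This is also an advantage.

*Against (mechanism).*
- The most acidic proton of A2 is C6–H, and its enolate switches off the C5 ester as an electrophile.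
- C4a becomes nucleophilic only after a second, vinylogous deprotonation at the tertiary, hindered C8–H.
- The same strong base meets C3–H, which is α to C4 and β to O1. Epimerisation, β-elimination that opens ring C, and loss of the silyloxy group all compete.

*Step economy.* A2 needs a long, largely linear build-up that still includes C-alkylation with the same β-branched lavandulyl electrophile. It would probably be longer and less convergent than the 9-step longest sequence chosen here. Its endgame, one or two deprotections, is about equal.

**Alternative 2:** The cut is C2–C3 together with C3–O.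

*Forward key step.* The enolate of the ring A chloromethyl ketone A4 would add to aldehyde 15 under a chiral quaternary ammonium phase-transfer catalyst. The chlorohydrin alkoxide would then close to the trans epoxide A3, which is the same compound as 21.

*In favour.*
- Bond formation, epoxide closure and both stereocentres come in one step.
- The ring B partner is 15 itself, no pressurised gas is used, and step 10 disappears.
- The plan is about one step shorter overall and equal in the longest linear sequence, so on step economy it is slightly better.

*Against (structure).* A4 still requires C4a of the fully substituted ring A to be acylated, most plausibly from 13, so the hardest fragment is not simplified.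

*Against (mechanism).*
- Aldehyde 15 is deactivated by two donor oxygens, so the aldol addition is reversible. Stereocontrol then shifts to the ring closure, where both the cis/trans ratio and the enantioselectivity are harder to govern than oxygen transfer to a preformed E-enone.
- The enolate lies next to a carbonyl twisted by two ortho groups.
- The hydroxide phase threatens the aryl silyl ether, which is activated by the ortho acyl group. Once the C8a phenoxide is free it can displace the chloride and close a five-membered ring, which ends the route.

The chosen plan pays one extra step for two transformations, each of which rests on a broader base of analogous cases.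

**Alternative 3:** The cuts are O1–C8a and C4–C4a.

*Forward key step.* A fluoride source would turn the o-silylaryl triflate A6 into the aryne A8. The C2 alkoxide of the anti β-hydroxy ester A7 would add at C8a, and the C4a aryl anion would attack the ester to give the fully protected flavanonol A5.

*In favour.*
- Ring C and two bonds are made in one operation, which is more convergent than the chosen three-step passage from 13 to 23.
- C2 and C3 come from a small acyclic ester made by dependable aldol chemistry, independent of the bulky ring A. This is an advantage over a catalyst that must accommodate 20.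
- The C5 alkoxy group polarises A8 so that nucleophiles prefer the remote carbon C8a. That is the wanted sense, so regiochemistry is at least equal to the chosen plan.

*Against.*
- Aliphatic alkoxides are modest aryne partners, and C8a is shielded by the branched C8 chain.
- The aryl anion can be protonated before it reaches the ester.
- The aldolate of A7 can fragment by a retro-aldol path, which is easy with an electron-rich aryl group and would scramble both stereocentres.
- The isopropenyl group tethered next to C8a offers A8 an intramolecular ene or cycloaddition escape.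
- Fluoride also endangers the side-chain silyl ether.

*Step economy.* A6 needs the same hexasubstituted ring plus a silyl/triflate pair, so the saving after fragment union is offset before it.

Key step: step 11

Assumption: enantiopure (R)-lavandulol 10 is taken as a commercial compound. Flavonoid numbering (O1, C2, C3, C4, C4a, C5–C8, C8a, primed ring B) is used for all intermediates, and "(2S)-lavandulyl" means (2S)-5-methyl-2-(prop-1-en-2-yl)hex-4-en-1-yl.

## Route

Step 1
Reactants: 1 3-methylbutane-1,3-diol
Product: 2 4-iodo-2-methylbutan-2-ol
Conditions: I2, PPh3, imidazole, CH2Cl2, 0 °C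
Reagents that add atoms: iodine, [I][I]
Why: Appel-type iodination; the alkoxyphosphonium ion forms and is displaced by iodide only at the unhindered primary carbinol, while the tertiary hydroxyl is too hindered to react at 0 °C.

Step 2
Reactants: 2 4-iodo-2-methylbutan-2-ol
Product: 3 triethyl[(4-iodo-2-methylbutan-2-yl)oxy]silane
Conditions: TESOTf, 2,6-lutidine, CH2Cl2, 0 °C
Reagents that add atoms: triethylsilyl trifluoromethanesulfonate, CC[Si](CC)(CC)OS(=O)(=O)C(F)(F)F
Why: Silylation of a tertiary alcohol needs the triflate; the ether prevents alkoxide formation (and oxetane closure) in step 5 and is later removable under very mild aqueous acid.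

Step 3
Reactants: 4 phloroglucinol
Product: 5 3,5-bis(methoxymethoxy)phenol
Conditions: MOMCl (2.0 equiv), iPr2NEt, DMF, 0 °C to rt
Reagents that add atoms: chloromethyl methyl ether, COCCl
Why: O-alkylation of the phenol; the reaction is statistical, the bis-ether is separated by chromatography and the mono-ether can be resubmitted. It creates the two-plus-one pattern of ring A oxygens on which all later regiochemistry rests.

Step 4
Reactants: 5 3,5-bis(methoxymethoxy)phenol
Product: 6 [3,5-bis(methoxymethoxy)phenoxy]triisopropylsilane
Conditions: TIPSCl, imidazole, DMF, rt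
Reagents that add atoms: chlorotriisopropylsilane, CC(C)[Si](Cl)(C(C)C)C(C)C
Why: Standard phenol silylation; the future C8a oxygen receives a fluoride-labile group orthogonal to the acetals, which is also a poor and bulky directing group for lithiation.

Step 5
Reactants: 6 [3,5-bis(methoxymethoxy)phenoxy]triisopropylsilane; 3 triethyl[(4-iodo-2-methylbutan-2-yl)oxy]silane
Product: 8 {3,5-bis(methoxymethoxy)-4-[3-methyl-3-(triethylsilyloxy)butyl]phenoxy}triisopropylsilane, via C6 aryllithium 7 (not isolated)
Conditions: n-BuLi, THF, 0 °C; then 3, DMPU, 0 °C to rt
Reagents that add atoms: none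
Why: Directed ortho-metalation occurs at the one carbon flanked by two chelating acetal groups, the silyl ether shielding the other two positions. The aryllithium is para to the silyl ether, so no silyl migration can occur, and it is alkylated by SN2 at an unbranched primary iodide.

Step 6
Reactants: 8 {3,5-bis(methoxymethoxy)-4-[3-methyl-3-(triethylsilyloxy)butyl]phenoxy}triisopropylsilane
Product: 9 {2,6-diiodo-3,5-bis(methoxymethoxy)-4-[3-methyl-3-(triethylsilyloxy)butyl]phenoxy}triisopropylsilane
Conditions: NIS (2.3 equiv), NaHCO3, MeCN, 0 °C to rt, dark
Reagents that add atoms: N-iodosuccinimide, O=C1CCC(=O)N1I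
Why: Electrophilic aromatic iodination; the two open positions are equivalent by symmetry and each is ortho/para to three oxygen donors, so there is no regiochemical choice. The step precedes the arrival of any alkene, so the iodonium source has no competing target, and the buffer protects the acetals and the silyl ethers.

Step 7
Reactants: 10 (R)-lavandulol
Product: 11 (R)-lavandulyl iodide, (5R)-6-iodo-2-methyl-5-(prop-1-en-2-yl)hex-2-ene
Conditions: I2, PPh3, imidazole, CH2Cl2, 0 °C
Reagents that add atoms: iodine, [I][I]
Why: Appel-type iodination at the primary carbon; the adjacent stereocentre is not involved and stays R because CH2I still outranks isopropenyl. The buffered conditions leave both alkenes untouched.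

Step 8
Reactants: 11 (R)-lavandulyl iodide; 9 the symmetric ring A diiodide
Product: 13 {2-iodo-3,5-bis(methoxymethoxy)-4-[3-methyl-3-(triethylsilyloxy)butyl]-6-[(2S)-lavandulyl]phenoxy}triisopropylsilane (ring A iodide with iodine at C4a), via (R)-lavandulylzinc iodide 12 (not isolated)
Conditions: 11, Zn dust, LiCl, THF, 35 °C; then slow addition to 9 (1.4 equiv), Pd(OAc)2 (3 mol %), SPhos (6 mol %), THF, rt
Reagents that add atoms: none
Why: Zinc inserts into the primary C–I bond without touching the β-stereocentre, and Negishi C(sp3)–C(sp2) coupling with a bulky biarylphosphine favours reductive elimination over β-hydride elimination. Either iodine of 9 leads to the same product; mono-coupling is favoured by the excess of 9 (recovered), by slow addition of 12, and because 13 is more electron-rich and more crowded than 9. The descriptor changes from R to S through the priority switch only.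

Step 9
Reactants: 14 2,4-dihydroxybenzaldehyde
Product: 15 2,4-bis(methoxymethoxy)benzaldehyde
Conditions: NaH, MOMCl, DMF, 0 °C to rt
Reagents that add atoms: chloromethyl methyl ether, COCCl
Why: O-alkylation of the bis-phenoxide; full deprotonation with NaH overcomes the hydrogen bond of the ortho hydroxyl to the formyl group.

Step 10
Reactants: 15 2,4-bis(methoxymethoxy)benzaldehyde; 16 bis(4,4,5,5-tetramethyl-1,3,2-dioxaborolan-2-yl)methane
Product: 18 (E)-2-[2,4-bis(methoxymethoxy)phenyl]ethenylboronic acid pinacol ester, via lithiated diborylmethane 17 (not isolated)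
Conditions: 16, LiTMP (from n-BuLi and 2,2,6,6-tetramethylpiperidine), THF, 0 °C; then 15, −78 °C to rt
Reagents that add atoms: none
Why: Boron-Wittig olefination; the α-diboryl carbanion adds to the aldehyde and syn B–O elimination from the less crowded adduct gives the E-alkenylboronate in one step from the aldehyde.

Step 11
Reactants: 13 ring A iodide; 19 carbon monoxide; 18 (E)-styrenylboronic acid pinacol ester of ring B
Product: 20 (E)-3-[2,4-bis(methoxymethoxy)phenyl]-1-{2,4-bis(methoxymethoxy)-3-[3-methyl-3-(triethylsilyloxy)butyl]-5-[(2S)-lavandulyl]-6-(triisopropylsilyloxy)phenyl}prop-2-en-1-one (protected chalcone)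
Conditions: PdCl2(IPr)(3-chloropyridine) (5 mol %; IPr = 1,3-bis(2,6-diisopropylphenyl)imidazol-2-ylidene), K2CO3 (3 equiv), H2O (2 equiv), CO (4 bar), anisole, 80 °C
Reagents that add atoms: none
Why: This is a carbonylative Suzuki–Miyaura coupling: zerovalent palladium released from the carbene precatalyst inserts into the C4a–I bond of 13, 19 binds, and the electron-rich aryl group migrates onto it to give the aroyl–palladium iodide, a migration helped by relief of the strain between the metal and the two ortho oxygen substituents. Carbonate and hydroxide replace iodide on divalent palladium and activate 18, the styrenyl group is transferred with retention of geometry, and reductive elimination forms C3–C4 after C4a–C4. The closest known reactions are the carbonylative coupling of di-ortho-substituted aryl iodides with boronic acids under carbene–palladium catalysis and that of aryl iodides with alkenylboron reagents to give aryl vinyl ketones. No ring is closed and no stereocentre is created; only the E geometry of 18 is carried into 20. The selectivity required is carbonylative over direct coupling, and the substrate secures it because transmetalation at the crowded aryl–palladium stage is slow whereas uptake of the small 19 under 4 bar is fast. The strongly donating carbene keeps the metal active under 19. The lavandulyl alkenes are meta to C4a and cannot reach the metal for a Heck closure, and as tri- and 1,1-disubstituted alkenes they are poor intermolecular partners; the acetals and silyl ethers tolerate carbonate in anisole. The neutral acyl transfer avoids the competition between 1,2- and 1,4-addition that a ring A organometallic would face with a cinnamoyl electrophile.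

Step 12
Reactants: 20 protected chalcone
Product: 21 trans-epoxy ketone, 3R and 2S in flavonoid numbering (αR,βS), all protecting groups as in 20
Conditions: poly-L-leucine, urea–H2O2, DBU, THF, rt
Reagents that add atoms: urea–hydrogen peroxide, NC(N)=O.OO
Why: Juliá–Colonna epoxidation, the peptide-catalysed asymmetric Weitz–Scheffer reaction; hydroperoxide adds to C2 of the enone held at the N-terminus of the L-leucine helix and the peroxy-enolate closes, which for E-chalcones gives the (αR,βS) trans epoxide. A nucleophilic oxidant attacks only the electron-poor C2=C3 bond, so the lavandulyl alkenes are spared, and the non-aqueous medium spares the hindered aryl silyl ether.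

Step 13
Reactants: 21 trans-epoxy ketone
Product: 23 (2R,3R)-3-hydroxy-5,7-bis(methoxymethoxy)-2-[2,4-bis(methoxymethoxy)phenyl]-6-[3-methyl-3-(triethylsilyloxy)butyl]-8-[(2S)-lavandulyl]chroman-4-one, via C8a phenol epoxide 22 (not isolated)
Conditions: TBAF (1.05 equiv), AcOH (1.2 equiv), THF, 0 °C; pH 7 work-up; then PPTS (20 mol %), CH2Cl2, 0 °C to rt
Reagents that add atoms: none
Why: Buffered fluoride cleaves the aryl silyl ether far faster than the tertiary alkyl triethylsilyl ether and keeps the phenol protonated, which suppresses phenoxide attack at C3. Mild acid then opens the oxirane at C2, where the 2,4-dialkoxyphenyl group carries the positive charge, and the C8a hydroxyl closes ring C in the 6-endo mode with inversion (2S to 2R) while C3 keeps its R configuration; a looser, cation-like closure also ends in the trans isomer with both substituents equatorial. Since the C5 oxygen is still an acetal, only the C8a oxygen can close, which fixes the C6/C8 regiochemistry.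

Step 14
Reactants: 23 protected (2R,3R)-flavanonol
Product: 25 (2R,3R)-2-(2,4-dihydroxyphenyl)-3,5,7-trihydroxy-6-(3-hydroxy-3-methylbutyl)-8-[(2S)-lavandulyl]chroman-4-one (target), via pentakis(trimethylsilyl) ether 24 (not isolated)
Conditions: TMSOTf, 2,2'-bipyridyl, MeCN, 0 °C to rt; then AcOH–THF–H2O (3:1:1), rt
Reagents that add atoms: none
Why: Silyl triflate/bipyridyl-mediated acetal cleavage turns aryl methoxymethyl ethers into aryl trimethylsilyl ethers without free Brønsted acid, so neither the alkenes nor the C2–O1 bond is protonated. Aqueous acetic acid then hydrolyses all O–Si bonds, including the tertiary triethylsilyl ether, at an acidity too low to ionise the tertiary alcohol or hydrate the alkenes. No stereocentre is touched.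

## Compound list

1 | 3-methylbutane-1,3-diol | CC(C)(O)CCO | starting material
2 | 4-iodo-2-methylbutan-2-ol | CC(C)(O)CCI | intermediate
3 | triethyl[(4-iodo-2-methylbutan-2-yl)oxy]silane | CC(C)(CCI)O[Si](CC)(CC)CC | intermediate
4 | phloroglucinol | Oc1cc(O)cc(O)c1 | starting material
5 | 3,5-bis(methoxymethoxy)phenol | COCOc1cc(O)cc(OCOC)c1 | intermediate
6 | [3,5-bis(methoxymethoxy)phenoxy]triisopropylsilane | COCOc1cc(OCOC)cc(O[Si](C(C)C)(C(C)C)C(C)C)c1 | intermediate
7 | C6 aryllithium of 6 (lithium between the two acetal groups) | [Li]c1c(OCOC)cc(O[Si](C(C)C)(C(C)C)C(C)C)cc1OCOC | intermediate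
8 | {3,5-bis(methoxymethoxy)-4-[3-methyl-3-(triethylsilyloxy)butyl]phenoxy}triisopropylsilane | COCOc1cc(O[Si](C(C)C)(C(C)C)C(C)C)cc(OCOC)c1CCC(C)(C)O[Si](CC)(CC)CC | intermediate
9 | {2,6-diiodo-3,5-bis(methoxymethoxy)-4-[3-methyl-3-(triethylsilyloxy)butyl]phenoxy}triisopropylsilane | COCOc1c(I)c(O[Si](C(C)C)(C(C)C)C(C)C)c(I)c(OCOC)c1CCC(C)(C)O[Si](CC)(CC)CC | intermediate
10 | (R)-lavandulol | C=C(C)[C@@H](CC=C(C)C)CO | starting material
11 | (R)-lavandulyl iodide | C=C(C)[C@@H](CC=C(C)C)CI | intermediate
12 | (R)-lavandulylzinc iodide | C=C(C)[C@@H](CC=C(C)C)C[Zn]I | intermediate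
13 | ring A iodide: I at C4a, methoxymethyl ethers at C5 and C7, triisopropylsilyl ether at C8a, side-chain triethylsilyl ether at C6, (2S)-lavandulyl at C8 | C=C(C)[C@@H](CC=C(C)C)Cc1c(OCOC)c(CCC(C)(C)O[Si](CC)(CC)CC)c(OCOC)c(I)c1O[Si](C(C)C)(C(C)C)C(C)C | intermediate
14 | 2,4-dihydroxybenzaldehyde | O=Cc1ccc(O)cc1O | starting material
15 | 2,4-bis(methoxymethoxy)benzaldehyde | COCOc1ccc(C=O)c(OCOC)c1 | intermediate
16 | bis(4,4,5,5-tetramethyl-1,3,2-dioxaborolan-2-yl)methane | CC1(C)OB(CB2OC(C)(C)C(C)(C)O2)OC1(C)C | starting material
17 | lithiated diborylmethane | [Li]C(B1OC(C)(C)C(C)(C)O1)B1OC(C)(C)C(C)(C)O1 | intermediate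
18 | (E)-2-[2,4-bis(methoxymethoxy)phenyl]ethenylboronic acid pinacol ester | CC1(C)OB(/C=C/c2ccc(OCOC)cc2OCOC)OC1(C)C | intermediate
19 | carbon monoxide | [C-]#[O+] | starting material
20 | protected (E)-chalcone with the complete carbon skeleton | C=C(C)[C@@H](CC=C(C)C)Cc1c(OCOC)c(CCC(C)(C)O[Si](CC)(CC)CC)c(OCOC)c(C(=O)/C=C/c2ccc(OCOC)cc2OCOC)c1O[Si](C(C)C)(C(C)C)C(C)C | intermediate
21 | trans-chalcone epoxide, 3R,2S in flavonoid numbering | C=C(C)[C@@H](CC=C(C)C)Cc1c(OCOC)c(CCC(C)(C)O[Si](CC)(CC)CC)c(OCOC)c(C(=O)[C@@H]2O[C@H]2c2ccc(OCOC)cc2OCOC)c1O[Si](C(C)C)(C(C)C)C(C)C | intermediate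
22 | C8a phenol of the epoxide 21 | C=C(C)[C@@H](CC=C(C)C)Cc1c(OCOC)c(CCC(C)(C)O[Si](CC)(CC)CC)c(OCOC)c(C(=O)[C@@H]2O[C@H]2c2ccc(OCOC)cc2OCOC)c1O | intermediate
23 | protected (2R,3R)-flavanonol (four aryl methoxymethyl ethers, side-chain triethylsilyl ether, free 3-OH) | C=C(C)[C@@H](CC=C(C)C)Cc1c(OCOC)c(CCC(C)(C)O[Si](CC)(CC)CC)c(OCOC)c2c1O[C@H](c1ccc(OCOC)cc1OCOC)[C@@H](O)C2=O | intermediate
24 | 3,5,7,2',4'-pentakis(trimethylsilyl) ether with side-chain triethylsilyl ether | C=C(C)[C@@H](CC=C(C)C)Cc1c(O[Si](C)(C)C)c(CCC(C)(C)O[Si](CC)(CC)CC)c(O[Si](C)(C)C)c2c1O[C@H](c1ccc(O[Si](C)(C)C)cc1O[Si](C)(C)C)[C@@H](O[Si](C)(C)C)C2=O | intermediate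
25 | (2R,3R)-2-(2,4-dihydroxyphenyl)-3,5,7-trihydroxy-6-(3-hydroxy-3-methylbutyl)-8-[(2S)-5-methyl-2-(prop-1-en-2-yl)hex-4-en-1-yl]chroman-4-one | C=C(C)[C@@H](CC=C(C)C)Cc1c(O)c(CCC(C)(C)O)c(O)c2c1O[C@H](c1ccc(O)cc1O)[C@@H](O)C2=O | target

## Step count and least certain steps

Total step count: 14. Longest linear sequence: 9 steps from 4 (steps 3, 4, 5, 6, 8, 11, 12, 13, 14).

**Step 11 (key step).**
- *What may go wrong.* Transmetalation of the pinacol ester may stall at the crowded aroyl–palladium centre, followed by hydrolysis of the aroyl–metal bond or deactivation of the catalyst under 19. Coupling without uptake of 19 is also possible. The C8a silyl group may be lost to base once the ortho ketone has made it a better leaving group.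
- *Fallback, from 13 and 15, returning at 20.* The carbonyl carbon is brought in as an aldehyde instead of a gas.
  1. Wittig reaction of 15 with (triphenylphosphoranylidene)acetaldehyde (toluene, 80 °C) gives (E)-3-[2,4-bis(methoxymethoxy)phenyl]prop-2-enal F1.
  2. Iodine–magnesium exchange of 13 with iPrMgCl·LiCl (THF, 0 °C) gives the C4a arylmagnesium chloride F2, which does not undergo silyl migration.
  3. 1,2-Addition of F2 to F1 at −40 °C gives the C4 allylic alcohol F3 as a mixture of C4 epimers.
  4. MnO2 in CH2Cl2 oxidises this doubly activated alcohol to 20 without touching the isolated alkenes.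

**Step 8.**
- *What may go wrong.* A second coupling may occur at the remaining C–I bond, because the catalyst can stay on the ring after the first reductive elimination. β-Hydride elimination at the allylic tertiary C–H of the alkylpalladium intermediate would lead to hydrodeiodination.
- *Fallback, from 8, returning at 13.* The two halogens are made different.
  1. NBS (1 equiv, MeCN, 0 °C) gives the monobromide F4.
  2. NIS gives the bromo iodide F5.
  3. Negishi coupling with 12 occurs only at the C–I bond and gives the C4a bromide F6.
  4. Bromine–lithium exchange (t-BuLi, 2 equiv, THF, −78 °C) gives the C4a aryllithium F7. It is quenched at once with I2 at −78 °C, a temperature at which migration of the bulky silyl group is slow, to give 13.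

**Step 12.**
- *What may go wrong.* Oxygen transfer may be slow and facial selectivity poor, because 20 is much larger than a simple chalcone and its C2 is deactivated by two donor oxygens. Long exposure to hydroperoxide and DBU also risks desilylation.
- *Fallback, from 20, returning at 23.* Catalyst control is given up, and the resident lavandulyl stereocentre is used to make the products separable.
  1. Epoxidation with urea–H2O2 and DBU without the peptide gives 21 together with its (3S,2R) trans-epoxide diastereomer F8.
  2. The mixture is taken through the conditions of step 13, F8 passing through its C8a phenol F9.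
  3. 23 is separated from the (2S,3S)-flavanonol diastereomer F10 by preparative HPLC.

**Step 13.**
- *What may go wrong.* The liberated oxygen may close prematurely at C3 (5-exo) while the medium is still basic. A 1,2-aroyl shift may occur after ionisation at C2. Configuration at C2 may be partly lost.
- *Fallback, from 21, returning at 23.* The order is changed to open first, unmask second, close third.
  1. Phenylmethanethiol with catalytic BF3·OEt2 (CH2Cl2, −78 °C) opens the oxirane at C2 while the C8a oxygen is still silylated. This gives the β-benzylsulfanyl α-hydroxy ketone F11, with C3 spatially unchanged and C2 as epimers.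
  2. Buffered TBAF gives its C8a phenol F12.
  3. AgBF4 (CH2Cl2, 0 °C) activates sulfur as a leaving group, so ring C closes under thermodynamic control to the trans product 23.

**Step 14.**
- *What may go wrong.* Acetal exchange may be incomplete at the doubly flanked C5 and C7 positions, which forces longer exposure. In the hydrolytic stage, the C5 or C7 phenol may close a chroman onto the tertiary alcohol or an alkene, and C2 may epimerise through C2–O1 ionisation.
- *Fallback, from 23, returning at 25.* The release step is moved from hydrolysis to fluoride.
  1. TESOTf and 2,2'-bipyridyl (MeCN, rt) convert the aryl acetals directly into aryl triethylsilyl ethers and silylate the 3-OH, giving the isolable hexakis(triethylsilyl) ether F13.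
  2. F13 can be purified, and HF·pyridine buffered with pyridine (THF, 0 °C) then strips all silyl groups to give 25.

## Further compounds

F1 | step 11 | (E)-3-[2,4-bis(methoxymethoxy)phenyl]prop-2-enal | O=C/C=C/c1ccc(OCOC)cc1OCOC
F2 | step 11 | C4a arylmagnesium chloride derived from 13 | C=C(C)[C@@H](CC=C(C)C)Cc1c(OCOC)c(CCC(C)(C)O[Si](CC)(CC)CC)c(OCOC)c([Mg]Cl)c1O[Si](C(C)C)(C(C)C)C(C)C
F3 | step 11 | C4 allylic alcohol (C4 epimers, E alkene) | C=C(C)[C@@H](CC=C(C)C)Cc1c(OCOC)c(CCC(C)(C)O[Si](CC)(CC)CC)c(OCOC)c(C(O)/C=C/c2ccc(OCOC)cc2OCOC)c1O[Si](C(C)C)(C(C)C)C(C)C
F4 | step 8 | monobromide of 8 | COCOc1cc(O[Si](C(C)C)(C(C)C)C(C)C)c(Br)c(OCOC)c1CCC(C)(C)O[Si](CC)(CC)CC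
F5 | step 8 | bromo iodide of 8 | COCOc1c(I)c(O[Si](C(C)C)(C(C)C)C(C)C)c(Br)c(OCOC)c1CCC(C)(C)O[Si](CC)(CC)CC
F6 | step 8 | C4a bromide analogue of 13 | C=C(C)[C@@H](CC=C(C)C)Cc1c(OCOC)c(CCC(C)(C)O[Si](CC)(CC)CC)c(OCOC)c(Br)c1O[Si](C(C)C)(C(C)C)C(C)C
F7 | step 8 | C4a aryllithium | C=C(C)[C@@H](CC=C(C)C)Cc1c(OCOC)c(CCC(C)(C)O[Si](CC)(CC)CC)c(OCOC)c([Li])c1O[Si](C(C)C)(C(C)C)C(C)C
F8 | step 12 | (3S,2R) trans-epoxide diastereomer of 21 | C=C(C)[C@@H](CC=C(C)C)Cc1c(OCOC)c(CCC(C)(C)O[Si](CC)(CC)CC)c(OCOC)c(C(=O)[C@H]2O[C@@H]2c2ccc(OCOC)cc2OCOC)c1O[Si](C(C)C)(C(C)C)C(C)C
F9 | step 12 | C8a phenol of F8 | C=C(C)[C@@H](CC=C(C)C)Cc1c(OCOC)c(CCC(C)(C)O[Si](CC)(CC)CC)c(OCOC)c(C(=O)[C@H]2O[C@@H]2c2ccc(OCOC)cc2OCOC)c1O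
F10 | step 12 | (2S,3S)-flavanonol diastereomer of 23 | C=C(C)[C@@H](CC=C(C)C)Cc1c(OCOC)c(CCC(C)(C)O[Si](CC)(CC)CC)c(OCOC)c2c1O[C@@H](c1ccc(OCOC)cc1OCOC)[C@H](O)C2=O
F11 | step 13 | β-benzylsulfanyl α-hydroxy ketone (C3 as in 21, C2 epimers) | C=C(C)[C@@H](CC=C(C)C)Cc1c(OCOC)c(CCC(C)(C)O[Si](CC)(CC)CC)c(OCOC)c(C(=O)[C@H](O)C(SCc2ccccc2)c2ccc(OCOC)cc2OCOC)c1O[Si](C(C)C)(C(C)C)C(C)C
F12 | step 13 | C8a phenol of F11 | C=C(C)[C@@H](CC=C(C)C)Cc1c(OCOC)c(CCC(C)(C)O[Si](CC)(CC)CC)c(OCOC)c(C(=O)[C@H](O)C(SCc2ccccc2)c2ccc(OCOC)cc2OCOC)c1O
F13 | step 14 | hexakis(triethylsilyl) ether of 25 | C=C(C)[C@@H](CC=C(C)C)Cc1c(O[Si](CC)(CC)CC)c(CCC(C)(C)O[Si](CC)(CC)CC)c(O[Si](CC)(CC)CC)c2c1O[C@H](c1ccc(O[Si](CC)(CC)CC)cc1O[Si](CC)(CC)CC)[C@@H](O[Si](CC)(CC)CC)C2=O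
A1 | alternative 1 | (2R,3R)-flavanonol with free C5 and C7 hydroxyls, 3-O-tert-butyldimethylsilyl, ring B methoxymethyl ethers, side-chain triethylsilyl ether | C=C(C)[C@@H](CC=C(C)C)Cc1c(O)c(CCC(C)(C)O[Si](CC)(CC)CC)c(O)c2c1O[C@H](c1ccc(OCOC)cc1OCOC)[C@@H](O[Si](C)(C)C(C)(C)C)C2=O
A2 | alternative 1 | enantiopure 2,3-dihydropyran-4-one carrying the C8–C7–C6–C5 β-keto ester chain on C8a (C6 and C8 epimers) | C=C(C)[C@@H](CC=C(C)C)CC(C(=O)C(CCC(C)(C)O[Si](CC)(CC)CC)C(=O)OC)C1=CC(=O)[C@H](O[Si](C)(C)C(C)(C)C)[C@@H](c2ccc(OCOC)cc2OCOC)O1
A3 | alternative 2 | trans-chalcone epoxide, 3R,2S (identical with 21) | C=C(C)[C@@H](CC=C(C)C)Cc1c(OCOC)c(CCC(C)(C)O[Si](CC)(CC)CC)c(OCOC)c(C(=O)[C@@H]2O[C@H]2c2ccc(OCOC)cc2OCOC)c1O[Si](C(C)C)(C(C)C)C(C)C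
A4 | alternative 2 | ring A chloromethyl ketone | C=C(C)[C@@H](CC=C(C)C)Cc1c(OCOC)c(CCC(C)(C)O[Si](CC)(CC)CC)c(OCOC)c(C(=O)CCl)c1O[Si](C(C)C)(C(C)C)C(C)C
A5 | alternative 3 | fully protected (2R,3R)-flavanonol (methoxymethyl ethers at C3, C5, C7, C2', C4') | C=C(C)[C@@H](CC=C(C)C)Cc1c(OCOC)c(CCC(C)(C)O[Si](CC)(CC)CC)c(OCOC)c2c1O[C@H](c1ccc(OCOC)cc1OCOC)[C@@H](OCOC)C2=O
A6 | alternative 3 | o-silylaryl triflate of ring A (trimethylsilyl at C4a, triflate at C8a) | C=C(C)[C@@H](CC=C(C)C)Cc1c(OCOC)c(CCC(C)(C)O[Si](CC)(CC)CC)c(OCOC)c([Si](C)(C)C)c1OS(=O)(=O)C(F)(F)F
A7 | alternative 3 | methyl (2R,3R)-3-[2,4-bis(methoxymethoxy)phenyl]-3-hydroxy-2-(methoxymethoxy)propanoate | O[C@H](c1ccc(OCOC)cc1OCOC)[C@@H](OCOC)C(=O)OC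
A8 | alternative 3 | C4a–C8a aryne of ring A | C=C(C)[C@@H](CC=C(C)C)CC1=C(OCOC)C(CCC(C)(C)O[Si](CC)(CC)CC)=C(OCOC)C#C1
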